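The readings come from a simulation on assumed constants; the scatter is artificial.

The reading was set for 8.0 d, but theta stood at 43% E by 2.08 d and at 42% at 8.00 d, so I took that time to ask where a flask stops, not how fast it gets there.

| flask | J | D | Z | remark | time |
|---|---|---|---|---|---|
| alpha | 2 M | 0.63 M | 100 mM | run made earlier |  |
| eta | 2 M | 1.6 M | 100 mM | run made earlier |  |
| theta | 1.3 M | 1.4 M | 100 mM | run made earlier |  |
| larch | 2.0 M | 1.00 M | 150 mM |  | 8.0 d |
| maple | 0.50 M | 0.800 M | 100 mM |  | 8.0 d |
| cedar | 2.0 M | 0.500 M | 100 mM |  | 8.0 d |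
| oak | 2.0 M | 1.40 M | 100 mM |  | 8.0 d |
| ash | 2.0 M | 1.40 M | 400 mM |  | 8.0 d |

| run | time / d | E / % | J / % |
|---|---|---|---|
| alpha | 0.625 | 17 | 84 |
| alpha | 1.25 | 18 | 82 |
| alpha | 2.50 | 14 | 84 |
| alpha | 4.00 | 20 | 84 |
| alpha | 8.00 | 16 | 86 |
| eta | 1.67 | 42 | 59 |
| eta | 3.00 | 40 | 62 |
| eta | 5.00 | 41 | 62 |
| eta | 6.00 | 38 | 58 |
| eta | 8.00 | 39 | 60 |
| theta | 0.625 | 38 | 63 |
| theta | 2.08 | 43 | 58 |
| theta | 4.00 | 42 | 58 |
| theta | 6.00 | 42 | 56 |
| theta | 8.00 | 42 | 59 |

(standard deviation of a reading: 2 percentage points)

1. the flasks put in order of amount of E, in percent of the J charged, best first, at 8.0 d (larch / maple / cedar / oak / ash)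
2. the amount of E, in percent of the J charged of the flask you put first, at 8.0 d
3. the amount of E, in percent of the J charged of the flask you put last, at 8.0 d

- no earlier run changes the charge of Z; that part of a forecast is a guess

Theta still held 59% of its J at the end, so J had not stopped it. In theta E and J summed close to the charge, so I gave J no other path. But theta's E came to 39.0% of the D charged. So I supposed that D, the limiting reagent, went two ways: with J over Z to E, and away by a loss of its own.

Let m be the cJ at which D divides evenly between the two paths, so that a share cJ/(cJ+m) reaches E. Summed over a run that has used up its D, at a fixed cZ, D charged equals E formed plus m times ln(J charged/J left). Theta's last reading, whose logarithm is the largest, gave 1.57 M, the crossing concentration. Eta's gave 1.66 M and alpha's 1.78 M.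

No run varied Z, so I guessed that m goes inversely with cZ, which put it at 0.392 M in ash and 1.05 M in larch. Taking the share first at the charged cJ, then at the cJ midway through the run, I reckoned ash 54.8%, oak 35.4%, maple 32.7%, larch 30.8% and cedar 13.6%.

The forecast gave ash > oak > maple > larch > cedar, with 35.5% for ash and 14.4% for cedar, on the ground that “A catalyst should not move an equilibrium”, and there it parted from my reckoning.

The flasks gave ash > oak > maple > larch > cedar, with ash at 54.5% and cedar at 13.6%.

    J + D + Z → Z + E (k = 0.829 /M²/h)
    D → G (k = 0.130 /h)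

In ash at 0.0395 d, D had a half-life of 0.060 d by the path to E against 0.22 d by the path to G, a split of 3.71 to one, which at my m for ash belongs to a cJ of 1.45 M, between the 2.0 M charged and the 0.909 M left at the end. By 4.00 d ash held 0% of its D and E stood at 54.5%, as it did at 80.0 d.

For the neighbour of ash with 1.0 M of Z, the same guess put m at 0.157 M, and the same two passes gave 62.7%. That flask gave 62.3%.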